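Readings and results were computed on assumed constants; the scatter is artificial.

A reading at 10 d means little until you hold it against the lifetime of the substrate. The flasks asked about differ in temperature, so their lifetimes differ too.

| flask | substrate | solid activator | temperature | remark | time |
|---|---|---|---|---|---|
| Wednesday's | 0.17 M | 2.1 equiv | −20 °C | run made earlier |  |
| Monday's | 0.17 M | 3.3 equiv | 5 °C | run made earlier |  |
| Saturday's | 0.26 M | 1.5 equiv | −20 °C | run made earlier |  |
| dawn | 0.17 M | 1.50 equiv | −15 °C |  | 10 d |
| noon | 0.17 M | 1.50 equiv | 25 °C |  | 10 d |
| winter | 0.17 M | 1.50 equiv | 5 °C |  | 10 d |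

- Wednesday's (time / d: ring / %, substrate / %): 0.833: 1.0, 99.9; 1.25: 0, 97.9; 2.00: 1.6, 95.3; 4.00: 0.3, 91.5; 6.00: 2.1, 87.6; 10.0: 1.5, 81.2
- Monday's (time / d: ring / %, substrate / %): 0.625: 0, 88.0; 1.04: 1.1, 76.3; 1.67: 2.0, 65.8; 2.00: 4.2, 60.1; 3.00: 8.7, 45.9; 4.00: 12.9, 33.9
- Saturday's (time / d: ring / %, substrate / %): 0.833: 1.0, 97.0; 1.67: 0, 98.1; 3.00: 0.6, 94.8; 5.00: 1.5, 89.4; 10.0: 0, 79.9

(standard deviation of a reading: 1 percentage point)

- a species is counted by the substrate in it: one open dimer counts as two
- given per volume of solution although it is solid: solid activator
- on the list of suspects stand: ring -> over-reaction product; activated form -> ring; solid activator <-> activator; substrate + activated form -> open dimer; substrate + activator -> activated form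
- at the start none of the solid activator is in solution

1. the best flask by amount of ring, in percent of the substrate charged; "all alike" if 1.5 percentage points covers them all (dawn / noon / winter / all alike)
2. amount of ring at the end, in percent of the substrate charged, dawn
3. amount of ring at the end, in percent of the substrate charged, noon
4. amount of ring at the end, in percent of the substrate charged, winter

While solid activator lies in a flask, I take the dissolved activator as constant. The substrate then decays pseudo-first-order, and its lifetime is the reading time divided by the logarithm of charged over left. Wednesday's run gives 48.0 d. Saturday's run, at another substrate strength and another loading of solid activator, gives 44.6 d, a gap the scatter covers. Monday's run gives the substrate lifetime at 5 °C, 3.70 d, and winter stands at that temperature.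

Now turn the question round. For dawn to lead, I would want its substrate past one lifetime by the reading. Taking the logarithm of the lifetime as straight in temperature, I get 28.8 d for dawn. That is 0.347 of a lifetime, with 70.7 % of the substrate left, so dawn stands far from that. Winter gets 2.70 lifetimes, which reckons to 6.70 % of its substrate left. For noon, the same line, extrapolated, gives 0.476 d, or 21.0 lifetimes. So noon's ring has a long wait to survive if the suspected step to over-reaction product is fast there, and no earlier run stands above 5 °C. My reckoning reaches the substrate, not the ring, but I back winter.

The forecast takes noon, with 2.4 % at dawn, 75 % at noon and 42 % in winter, and it grants that “dimer formation and over-reaction are unmeasured and could take a real share”. We part on the best flask.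

The best flask is winter, with 35.7 % ring, against 1.05 % at dawn and 0.626 % at noon.

    ring → over-reaction product (k = 0.0240 /h, Ea = 106 kJ/mol)
    activated form → ring (k = 0.0750 /h, Ea = 88.0 kJ/mol)
    solid activator ⇌ activator, rate k3*(cs3 - [activator]) while solid is left; crystals form when [activator] > cs3 (solubility = 0.0870 M, k = 0.820 /h)
    substrate + activated form → open dimer (k = 0.300 /M/h, Ea = 69.0 kJ/mol)
    substrate + activator → activated form (k = 0.590 /M/h, Ea = 57.0 kJ/mol)
    (constants at 25 °C)

Noon holds 71.3 % as over-reaction product at 10.0 d. For a flask like noon kept at 10 °C, the line carried on from 3.70 d at 5 °C gives a lifetime of 2.21 d, which reckons to 1.08 % substrate left. That flask holds 1.50 % substrate and 43.2 % ring at 10.0 d.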